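The earlier runs and the new flask were computed on assumed constants, noise included.

The meeting took the easy step first: in the alder run Sbt reads 0 % by 2.50 d, so from then on the Sbt.Oth2 readings show a fade, and a fade can be handled like any decay.

- alder: Sbt 2 M; Oth 200 mM (held); run made earlier
- flask: Sbt 3.0 M; Oth 200 mM (held); time 10 d

alder run (percent of the Sbt charged)

| time / d | Sbt.Oth2 / % | Sbt / % |
|---|---|---|
| 2.50 | 20.2 | 0 |
| 5.00 | 11.4 | 0.1 |
| 8.00 | 6.7 | 0 |
| 10.0 | 5.2 | 0.2 |
| 12.0 | 3.3 | 0 |

(readings scatter by 0.5 percentage points)

- at the start none of Oth is in solution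
- Oth2 is what Oth becomes in solution

- the Sbt.Oth2 standing at 10 d, as a percentage of the Sbt charged
- concentration of Oth2 in solution at 10 d, in percent of saturation

The chair proposed replacing the curve by one mean: the span between first and last reading divided by the logarithm of their ratio, 5.24 d, minuted as the fade time. The analyst checked what that mean hides. The alder stretch up to 5.00 d gives 4.37 d, the stretch from 8.00 d gives 5.65 d, and the analyst held that a scatter of 0.5 percentage points on readings this small covers the gap. The chemist objected that the flask charges 3.0 M, not 2 M. The chair replied that a first-order fade with a fixed time constant takes the same share per day at any amount. So the meeting, assuming as a guess that the flask stands at alder's percentage at 2.50 d and fades with the same time constant, committed to 4.83 % at 10 d, and to no figure for the saturation of Oth2.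

The forecast gives 3.8 % and 99 %, holding that the adduct “fades about as 1/t”, and its y lies below the meeting's.

The flask gives 4.43 % and 81.8 %.

    Oth2 + Sbt.Oth2 → Sdp2 (k = 0.0480 M⁻¹ h⁻¹)
    Sbt → Sdp (k = 0.130 h⁻¹)
    Oth ⇌ Oth2, rate k3*(csat - [Oth2]) (kL = 0.840 h⁻¹)
    2 Oth2 → Pdt (k = 0.550 M⁻¹ h⁻¹)
    Sbt + Oth2 → Sbt.Oth2 (k = 0.510 M⁻¹ h⁻¹)

In this flask [Oth2] stands at 0.162 M at 5.00 d and 0.164 M at 10.0 d, below 200 mM, while Pdt reaches 3.35 M. With [Oth2] this steady, the fade in this flask is pseudo-first-order, and the fade time read from alder carries the flask's 11.3 % at 5.00 d to 4.35 % at 10 d. Two steps acting together have a part in the low standing: at 10 d, without Oth2 + Sbt.Oth2 → Sdp2 the flask holds 26.9 %, and without Sbt → Sdp it holds 20.9 %.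

Read at 4.0 d with the same charge, the neighbour flask should hold 13.9 % by the fade time, run backwards from 4.43 %. Computed, it holds 13.6 %.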